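**Plan**
- The target is read as an exo,exo-2,6-diaryl furofuran (1S,3aR,4S,6aR) carrying a syringyl group and a cis-(2S,3S)-2-aryl-3-(hydroxymethyl)-2,3-dihydrobenzofuran.
- Retrosynthesis: after removal of the protecting groups, the oxolane ring that carries the dihydrobenzofuranyl group is cut at its two C–C bonds to the ring-fusion carbons (OCH2–CH and ArCH–CH). Its C–O–C triad (benzylic CH, ring O, OCH2) is a carbonyl ylide; the two fusion carbons are the alkene of a butenolide, which is the second furan ring at lactone oxidation level.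
- Forward: (S)-5-aryl butenolide 8 (Stetter, CBS, selenoxide elimination) and ylide precursor 18 (Mitsunobu, acetal, Pd(PPh3)4 diazo coupling, Rh2(R-PTTL)4 C–H insertion) are made separately. One [3+2] cycloaddition joins them and closes the first oxolane ring; the lactone is then turned into the second oxolane ring (diol, mesylate) and the protecting groups are removed.
- Stereochemistry: CBS reduction sets C5 of the butenolide, which steers the face of the cycloaddition and, with exo approach, sets three new centres. Rh2(R-PTTL)4 sets the cis-2,3 pair of the dihydrobenzofuran.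

Key step: step 11

Assumption: Rh2(R-PTTL)4 is taken to give the (2S,3R)-cis ester 16 in step 8; should the antipode form, Rh2(S-PTTL)4 is used without other change.

Abbreviations in names: Ar = 4-(benzyloxy)-3,5-dimethoxyphenyl; ArG = 4-(benzyloxy)-3-methoxyphenyl; TMS = trimethylsilyl; TBDPS = tert-butyldiphenylsilyl.

**Route**

Step 1
Reactants: 1 4-(benzyloxy)-3,5-dimethoxybenzaldehyde; 2 methyl acrylate
Product: 3 methyl 4-Ar-4-oxobutanoate
Conditions: 3-benzyl-5-(2-hydroxyethyl)-4-methylthiazolium chloride (cat.), Et3N, EtOH, 80 °C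
Reagents that add atoms: none
Why: Stetter reaction, in which the thiazolylidene-derived acyl anion equivalent of 1 adds 1,4 to the acrylate to give the 1,4-keto ester without forming a stereocentre.

Step 2
Reactants: 3 methyl 4-Ar-4-oxobutanoate
Product: 5 (5S)-5-Ar-dihydrofuran-2(3H)-one, via hydroxy ester 4 (not isolated)
Conditions: (R)-2-methyl-CBS-oxazaborolidine (10 mol %), BH3·SMe2, THF, −20 °C; MeOH; then PPTS (cat.), toluene, 60 °C
Reagents that add atoms: none
Why: Corey–Bakshi–Shibata reduction of the aryl alkyl ketone (aryl as the large group) should give the (S)-carbinol with the (R)-catalyst, and the γ-hydroxy ester lactonises under mild acid without touching the new centre.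

Step 3
Reactants: 5 (5S)-5-Ar-dihydrofuran-2(3H)-one
Product: 6 (5S)-5-Ar-3-(phenylselanyl)dihydrofuran-2(3H)-one (both C3 epimers)
Conditions: LDA, THF, −78 °C; PhSeBr
Reagents that add atoms: phenylselenenyl bromide, Br[Se]c1ccccc1
Why: α-selenenylation of the lactone lithium enolate; only the α-position is deprotonated, so C5 is untouched, and the C3 configuration is irrelevant because it is lost in step 4.

Step 4
Reactants: 6 (5S)-5-Ar-3-(phenylselanyl)dihydrofuran-2(3H)-one
Product: 8 (5S)-5-Ar-furan-2(5H)-one, via selenoxide 7 (not isolated)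
Conditions: H2O2 (30 % aq.), CH2Cl2, 0 °C to rt
Reagents that add atoms: none
Why: selenide oxidation followed by selenoxide syn-elimination toward C4 gives the butenolide under base-free conditions, which protects the acidic C5–H stereocentre.

Step 5
Reactants: 9 4-hydroxy-3-iodo-5-methoxybenzaldehyde (5-iodovanillin); 10 [4-(benzyloxy)-3-methoxyphenyl]methanol
Product: 11 4-{[4-(benzyloxy)-3-methoxybenzyl]oxy}-3-iodo-5-methoxybenzaldehyde
Conditions: PPh3, DIAD, THF, 0 °C to rt
Reagents that add atoms: none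
Why: Mitsunobu etherification of an acidic phenol with a reactive primary benzylic alcohol; no stereocentre is involved.

Step 6
Reactants: 11 4-{[4-(benzyloxy)-3-methoxybenzyl]oxy}-3-iodo-5-methoxybenzaldehyde; 12 (trimethylsilyl)methanol
Product: 13 bis[(trimethylsilyl)methyl] acetal of 11
Conditions: 12 (2.5 equiv in all), PPTS (cat.), benzene, reflux, Dean–Stark trap
Reagents that add atoms: (trimethylsilyl)methanol (second equivalent of 12), C[Si](C)(C)CO
Why: acid-catalysed acetalisation in which two molecules of the alcohol condense with the aldehyde under azeotropic removal of water; the acetal masks the aldehyde through steps 7 to 10 and already holds the OCH2SiMe3 group from which the ylide is later released.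

Step 7
Reactants: 13 bis[(trimethylsilyl)methyl] acetal of 11; 14 ethyl diazoacetate
Product: 15 ethyl 2-diazo-2-[2-{[4-(benzyloxy)-3-methoxybenzyl]oxy}-5-{bis[(TMS)methoxy]methyl}-3-methoxyphenyl]acetate
Conditions: Pd(PPh3)4 (5 mol %), Ag2CO3, Et3N, toluene, rt
Reagents that add atoms: none
Why: palladium-catalysed cross-coupling of an aryl iodide with a diazoacetate with retention of the diazo group (oxidative addition, Ag2CO3-assisted C–H metalation of the diazo ester, reductive elimination).

Step 8
Reactants: 15 aryl diazoacetate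
Product: 16 ethyl (2S,3R)-2-ArG-5-{bis[(TMS)methoxy]methyl}-7-methoxy-2,3-dihydro-1-benzofuran-3-carboxylate (2,3-cis)
Conditions: Rh2(R-PTTL)4 [dirhodium tetrakis(N-phthaloyl-(R)-tert-leucinate)] (1 mol %), toluene, −78 °C
Reagents that add atoms: none
Why: intramolecular 1,5 C–H insertion of the rhodium carbenoid into the electron-rich benzylic OCH2 group, for which this class of bulky chiral carboxylate catalysts gives the kinetic cis-2-aryl-3-carboxylate and sets both centres by catalyst control.

Step 9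
Reactants: 16 cis ethyl ester
Product: 17 [(2S,3S)-2-ArG-5-{bis[(TMS)methoxy]methyl}-7-methoxy-2,3-dihydro-1-benzofuran-3-yl]methanol (2,3-cis)
Conditions: LiAlH4, THF, −40 to −10 °C
Reagents that add atoms: none
Why: hydride reduction of the ester at low temperature is faster than enolisation at C3, so the cis relationship is kept (the descriptor at C3 changes only by priority); the acetal is inert to hydride.

Step 10
Reactants: 17 cis alcohol
Product: 18 TBDPS ether of 17
Conditions: TBDPSCl, imidazole, DMF, rt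
Reagents that add atoms: tert-butyl(chloro)diphenylsilane, CC(C)(C)[Si](Cl)(c1ccccc1)c1ccccc1
Why: standard silylation of a primary alcohol; TBDPS is chosen to survive AcCl/ZnBr2, CsF in MeCN, LiAlH4 and MsCl/pyridine.

Step 11
Reactants: 18 TBDPS-protected bis[(trimethylsilyl)methyl] acetal; 8 (5S)-5-Ar-furan-2(5H)-one
Product: 21 (3S,3aR,6S,6aS)-3-Ar-6-[(2S,3S)-2-ArG-3-(TBDPS-oxymethyl)-7-methoxy-2,3-dihydro-1-benzofuran-5-yl]tetrahydro-1H,3H-furo[3,4-c]furan-1-one (cis-fused; both aryl groups on the convex face), via chloro ether 19 (not isolated), via carbonyl ylide 20 (not isolated)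
Conditions: AcCl, ZnBr2 (cat.), CH2Cl2, 0 °C to rt; evaporate; then 8 (1.5 equiv), CsF, MeCN, 0 °C to rt
Reagents that add atoms: none
Why: Proposed new method: AcCl/ZnBr2 converts acetal 18 into α-chloro ether 19, which ionises to the aryl-stabilised oxocarbenium ion ArCH=O(+)–CH2SiMe3; fluoride removes the silyl group and leaves the non-stabilised carbonyl ylide 20, which adds as a three-atom 4π C–O–C unit across the electron-poor C3=C4 bond of butenolide 8 in a concerted suprafacial [3+2] cycloaddition. The closest known reaction type is the fluoride-induced 1,3-elimination of α-chloroalkyl (trimethylsilyl)methyl ethers to carbonyl ylides that are trapped by activated alkenes, extended here to an aryl-substituted ylide and a chiral 5-aryl butenolide. The oxolane ring is closed by this intermolecular [3+2] cycloaddition (two C–C bonds formed, ring built from the ylide C–O–C and the two alkene carbons), and the cis ring fusion at C3a and C6a follows from suprafacial addition to the cyclic Z-alkene. Regioselectivity is needed and should come from polarisation: the electron-rich aryl group stabilises positive charge at the benzylic terminus, so the nucleophilic CH2 terminus bonds to the lactone β-carbon and the benzylic terminus to the α-carbon. Facial selectivity is set by the C5 aryl group of 8 (addition anti to it, which fixes C3a and C6a), and the benzylic centre C6 requires the exo transition state in which the aryl group of the anti-configured ylide points away from the lactone ring, favoured on steric grounds. The lactone carbonyl is the activating helper and is removed in steps 12 and 13.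

Step 12
Reactants: 21 bicyclic lactone
Product: 22 (S)-Ar-[(3R,4R,5S)-5-(dihydrobenzofuranyl)-4-(hydroxymethyl)oxolan-3-yl]methanol (diol)
Conditions: LiAlH4, THF, 0 °C
Reagents that add atoms: none
Why: hydride reduction of the lactone to the 1,4-diol without change at any stereocentre; benzyl and TBDPS ethers are inert.

Step 13
Reactants: 22 diol
Product: 24 TBDPS/dibenzyl-protected furofuran, (1S,3aR,4S,6aR)-configured, via primary mesylate 23 (not isolated)
Conditions: MsCl (1.1 equiv), pyridine, 0 °C to rt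
Reagents that add atoms: none
Why: selective sulfonylation of the primary alcohol followed by intramolecular Williamson closure (5-exo-tet) by the benzylic hydroxyl forms the second oxolane ring with retention at the benzylic carbon, since no bond to it is broken.

Step 14
Reactants: 24 protected furofuran
Product: 25 primary alcohol with both phenols still benzylated
Conditions: Bu4NF, THF, rt
Reagents that add atoms: none
Why: fluoride cleavage of the silyl ether under non-acidic conditions that leave the benzylic ethers and all stereocentres untouched.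

Step 15
Reactants: 25 dibenzyl ether
Product: 26 target, 4-[(1S,3aR,4S,6aR)-4-[(2S,3S)-2-(4-hydroxy-3-methoxyphenyl)-3-(hydroxymethyl)-7-methoxy-2,3-dihydro-1-benzofuran-5-yl]tetrahydro-1H,3H-furo[3,4-c]furan-1-yl]-2,6-dimethoxyphenol
Conditions: H2 (1 atm), Pd/C (10 %), EtOAc, rt, stopped after uptake of two equivalents
Reagents that add atoms: none
Why: hydrogenolysis of aryl benzyl ethers is much faster than cleavage of the ring benzylic C–O bonds of the oxolanes and the dihydrobenzofuran, so short exposure under neutral conditions should free both phenols only.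

**Compound list**

1 | 4-(benzyloxy)-3,5-dimethoxybenzaldehyde | O=Cc1cc(OC)c(OCc2ccccc2)c(OC)c1 | starting material
2 | methyl acrylate | C=CC(=O)OC | starting material
3 | methyl 4-[4-(benzyloxy)-3,5-dimethoxyphenyl]-4-oxobutanoate | COC(=O)CCC(=O)c1cc(OC)c(OCc2ccccc2)c(OC)c1 | intermediate
4 | methyl (4S)-4-[4-(benzyloxy)-3,5-dimethoxyphenyl]-4-hydroxybutanoate | COC(=O)CC[C@H](O)c1cc(OC)c(OCc2ccccc2)c(OC)c1 | intermediate
5 | (5S)-5-[4-(benzyloxy)-3,5-dimethoxyphenyl]dihydrofuran-2(3H)-one | O=C1CC[C@@H](c2cc(OC)c(OCc3ccccc3)c(OC)c2)O1 | intermediate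
6 | (5S)-5-[4-(benzyloxy)-3,5-dimethoxyphenyl]-3-(phenylselanyl)dihydrofuran-2(3H)-one, C3 epimers | O=C1C([Se]c2ccccc2)C[C@@H](c2cc(OC)c(OCc3ccccc3)c(OC)c2)O1 | intermediate
7 | selenoxide of 6 | O=C1C([Se](=O)c2ccccc2)C[C@@H](c2cc(OC)c(OCc3ccccc3)c(OC)c2)O1 | intermediate
8 | (5S)-5-[4-(benzyloxy)-3,5-dimethoxyphenyl]furan-2(5H)-one | O=C1C=C[C@@H](c2cc(OC)c(OCc3ccccc3)c(OC)c2)O1 | intermediate
9 | 4-hydroxy-3-iodo-5-methoxybenzaldehyde | O=Cc1cc(I)c(O)c(OC)c1 | starting material
10 | [4-(benzyloxy)-3-methoxyphenyl]methanol | OCc1ccc(OCc2ccccc2)c(OC)c1 | starting material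
11 | 4-{[4-(benzyloxy)-3-methoxybenzyl]oxy}-3-iodo-5-methoxybenzaldehyde | O=Cc1cc(I)c(OCc2ccc(OCc3ccccc3)c(OC)c2)c(OC)c1 | intermediate
12 | (trimethylsilyl)methanol | C[Si](C)(C)CO | starting material
13 | bis[(trimethylsilyl)methyl] acetal of 11 | C[Si](C)(C)COC(OC[Si](C)(C)C)c1cc(I)c(OCc2ccc(OCc3ccccc3)c(OC)c2)c(OC)c1 | intermediate
14 | ethyl diazoacetate | CCOC(=O)C=[N+]=[N-] | starting material
15 | ethyl 2-diazo-2-[2-{[4-(benzyloxy)-3-methoxybenzyl]oxy}-5-{bis[(trimethylsilyl)methoxy]methyl}-3-methoxyphenyl]acetate | CCOC(=O)C(=[N+]=[N-])c1cc(C(OC[Si](C)(C)C)OC[Si](C)(C)C)cc(OC)c1OCc1ccc(OCc2ccccc2)c(OC)c1 | intermediate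
16 | ethyl (2S,3R)-2-[4-(benzyloxy)-3-methoxyphenyl]-5-{bis[(trimethylsilyl)methoxy]methyl}-7-methoxy-2,3-dihydro-1-benzofuran-3-carboxylate (cis) | COc1cc([C@H]2Oc3c(OC)cc(C(OC[Si](C)(C)C)OC[Si](C)(C)C)cc3[C@H]2C(=O)OCC)ccc1OCc1ccccc1 | intermediate
17 | [(2S,3S)-2-[4-(benzyloxy)-3-methoxyphenyl]-5-{bis[(trimethylsilyl)methoxy]methyl}-7-methoxy-2,3-dihydro-1-benzofuran-3-yl]methanol (cis) | COc1cc([C@H]2Oc3c(OC)cc(C(OC[Si](C)(C)C)OC[Si](C)(C)C)cc3[C@H]2CO)ccc1OCc1ccccc1 | intermediate
18 | tert-butyldiphenylsilyl ether of 17 | COc1cc([C@H]2Oc3c(OC)cc(C(OC[Si](C)(C)C)OC[Si](C)(C)C)cc3[C@H]2CO[Si](c2ccccc2)(c2ccccc2)C(C)(C)C)ccc1OCc1ccccc1 | intermediate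
19 | α-chloro (trimethylsilyl)methyl ether from 18, epimers at CHCl | COc1cc([C@H]2Oc3c(OC)cc(C(Cl)OC[Si](C)(C)C)cc3[C@H]2CO[Si](c2ccccc2)(c2ccccc2)C(C)(C)C)ccc1OCc1ccccc1 | intermediate
20 | carbonyl ylide ArCH=O(+)–CH2(−) from 19 | COc1cc([C@H]2Oc3c(OC)cc(C=[O+][CH2-])cc3[C@H]2CO[Si](c2ccccc2)(c2ccccc2)C(C)(C)C)ccc1OCc1ccccc1 | intermediate
21 | (3S,3aR,6S,6aS)-3-[4-(benzyloxy)-3,5-dimethoxyphenyl]-6-[(2S,3S)-2-[4-(benzyloxy)-3-methoxyphenyl]-3-{[(tert-butyldiphenylsilyl)oxy]methyl}-7-methoxy-2,3-dihydro-1-benzofuran-5-yl]tetrahydro-1H,3H-furo[3,4-c]furan-1-one | COc1cc([C@H]2Oc3c(OC)cc([C@H]4OC[C@H]5[C@@H]4C(=O)O[C@@H]5c4cc(OC)c(OCc5ccccc5)c(OC)c4)cc3[C@H]2CO[Si](c2ccccc2)(c2ccccc2)C(C)(C)C)ccc1OCc1ccccc1 | intermediate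
22 | (S)-[4-(benzyloxy)-3,5-dimethoxyphenyl][(3R,4R,5S)-5-(protected dihydrobenzofuran-5-yl)-4-(hydroxymethyl)oxolan-3-yl]methanol | COc1cc([C@H]2Oc3c(OC)cc([C@H]4OC[C@H]([C@H](O)c5cc(OC)c(OCc6ccccc6)c(OC)c5)[C@@H]4CO)cc3[C@H]2CO[Si](c2ccccc2)(c2ccccc2)C(C)(C)C)ccc1OCc1ccccc1 | intermediate
23 | primary methanesulfonate of 22 | COc1cc([C@H]2Oc3c(OC)cc([C@H]4OC[C@H]([C@H](O)c5cc(OC)c(OCc6ccccc6)c(OC)c5)[C@@H]4COS(C)(=O)=O)cc3[C@H]2CO[Si](c2ccccc2)(c2ccccc2)C(C)(C)C)ccc1OCc1ccccc1 | intermediate
24 | tert-butyl{[(2S,3S)-2-[4-(benzyloxy)-3-methoxyphenyl]-5-[(1S,3aR,4S,6aR)-4-[4-(benzyloxy)-3,5-dimethoxyphenyl]tetrahydro-1H,3H-furo[3,4-c]furan-1-yl]-7-methoxy-2,3-dihydro-1-benzofuran-3-yl]methoxy}diphenylsilane | COc1cc([C@H]2Oc3c(OC)cc([C@H]4OC[C@H]5[C@@H]4CO[C@@H]5c4cc(OC)c(OCc5ccccc5)c(OC)c4)cc3[C@H]2CO[Si](c2ccccc2)(c2ccccc2)C(C)(C)C)ccc1OCc1ccccc1 | intermediate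
25 | desilylated alcohol of 24 (both phenols benzylated) | COc1cc([C@H]2Oc3c(OC)cc([C@H]4OC[C@H]5[C@@H]4CO[C@@H]5c4cc(OC)c(OCc5ccccc5)c(OC)c4)cc3[C@H]2CO)ccc1OCc1ccccc1 | intermediate
26 | 4-[(1S,3aR,4S,6aR)-4-[(2S,3S)-2-(4-hydroxy-3-methoxyphenyl)-3-(hydroxymethyl)-7-methoxy-2,3-dihydro-1-benzofuran-5-yl]tetrahydro-1H,3H-furo[3,4-c]furan-1-yl]-2,6-dimethoxyphenol | COc1cc([C@H]2Oc3c(OC)cc([C@H]4OC[C@H]5[C@@H]4CO[C@@H]5c4cc(OC)c(O)c(OC)c4)cc3[C@H]2CO)ccc1O | target

**Step count**

Total steps: 15. Longest linear sequence: 11 steps (steps 5 to 15).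

**Steps most likely to fail**

1. Step 11. What may go wrong: fluoride may deprotonate C5 of the butenolide before cycloaddition (racemisation, or isomerisation to the 2(3H)-furanone); the ylide may collapse to the oxirane; exo/endo discrimination at the new benzylic carbon may be weak. The fallback uses known chemistry and forms the same two C–C bonds one after the other; it sets out from 8 and 18 and returns at 21. Benzophenone-sensitised irradiation of 8 in methanol adds a hydroxymethyl radical to C4 anti to the C5 aryl group and should give (4R,5S)-5-[4-(benzyloxy)-3,5-dimethoxyphenyl]-4-(hydroxymethyl)dihydrofuran-2(3H)-one F1. Acid-catalysed transacetalisation of 18 with F1 (PPTS, toluene, removal of (trimethylsilyl)methanol) gives the mixed lactonylmethyl (trimethylsilyl)methyl acetal F2. LiHMDS/Me3SiCl converts it into the trimethylsilyl ketene acetal F3, and Me3SiOTf in CH2Cl2 at −78 °C ionises the acetal with loss of the (trimethylsilyl)methoxy group so that the tethered oxocarbenium ion is captured by the ketene acetal in an intramolecular Mukaiyama aldol-type addition. The ring fusion is necessarily cis and the aryl group should take the convex face, giving 21.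

2. Step 8. What may go wrong: the catalyst may discriminate poorly between the enantiotopic C–H bonds, or the cis preference may erode, on this more substituted, acetal-bearing diazo ester. The fallback replaces catalyst control by resolution; it sets out from 17 of insufficient enantiomeric purity and returns to 17. Esterification with (S)-2-methoxy-2-phenylacetic acid (DCC, DMAP, CH2Cl2) gives the diastereomeric esters, from which the (S)-2-methoxy-2-phenylacetate of (2S,3S)-17 F4 is separated by crystallisation or chromatography (any trans isomer is removed at the same stage). Saponification (LiOH, THF/H2O) returns 17.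

3. Step 7. What may go wrong: oxidative addition at the ortho-alkoxy, electron-rich iodide may be slow, so that decomposition of the diazo ester by Pd(PPh3)4 and Ag2CO3 wins. The fallback installs the acetate first and the diazo group second; it sets out from 13 and returns at 15. Palladium-catalysed coupling of 13 with the Reformatsky reagent BrZnCH2CO2Et (Pd(dba)2, P(t-Bu)3, THF, rt) gives ethyl 2-[2-{[4-(benzyloxy)-3-methoxybenzyl]oxy}-5-{bis[(trimethylsilyl)methoxy]methyl}-3-methoxyphenyl]acetate F5. Regitz diazo transfer (4-acetamidobenzenesulfonyl azide, DBU, MeCN) converts it into 15.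

**Further compounds**

F1 | step 11 | (4R,5S)-5-[4-(benzyloxy)-3,5-dimethoxyphenyl]-4-(hydroxymethyl)dihydrofuran-2(3H)-one | O=C1C[C@H](CO)[C@@H](c2cc(OC)c(OCc3ccccc3)c(OC)c2)O1
F2 | step 11 | mixed acetal of the aldehyde underlying 18 with F1 and (trimethylsilyl)methanol, acetal epimers | COc1cc([C@H]2Oc3c(OC)cc(C(OC[Si](C)(C)C)OC[C@H]4CC(=O)O[C@@H]4c4cc(OC)c(OCc5ccccc5)c(OC)c4)cc3[C@H]2CO[Si](c2ccccc2)(c2ccccc2)C(C)(C)C)ccc1OCc1ccccc1
F3 | step 11 | trimethylsilyl ketene acetal of F2 | COc1cc([C@H]2Oc3c(OC)cc(C(OC[Si](C)(C)C)OC[C@H]4C=C(O[Si](C)(C)C)O[C@@H]4c4cc(OC)c(OCc5ccccc5)c(OC)c4)cc3[C@H]2CO[Si](c2ccccc2)(c2ccccc2)C(C)(C)C)ccc1OCc1ccccc1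
F4 | step 8 | (S)-2-methoxy-2-phenylacetate of (2S,3S)-17 | COc1cc([C@H]2Oc3c(OC)cc(C(OC[Si](C)(C)C)OC[Si](C)(C)C)cc3[C@H]2COC(=O)[C@@H](OC)c2ccccc2)ccc1OCc1ccccc1
F5 | step 7 | ethyl 2-[2-{[4-(benzyloxy)-3-methoxybenzyl]oxy}-5-{bis[(trimethylsilyl)methoxy]methyl}-3-methoxyphenyl]acetate | CCOC(=O)Cc1cc(C(OC[Si](C)(C)C)OC[Si](C)(C)C)cc(OC)c1OCc1ccc(OCc2ccccc2)c(OC)c1
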